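Both stereocentres sit side by side in the only ring (C2–C7). They are carbinol C6 (CH3, OH) and C7 (H, chain from C8), the latter pressed against quaternary C2, with the C6 oxygen and C8 on opposite ring faces. A vicinal anti carbon/oxygen pair of this kind is the footprint of β-alkylation and α-oxygenation of a cyclohexenone whose carbonyl, at C5, is only on loan. The plan therefore cuts C7–C8 and C6–O together. Asymmetric copper-catalysed 1,4-addition of a silylbutynyl Grignard reagent to achiral 2,4,4-trimethylcyclohex-2-enone, then oxidation of the resulting enolate in the same flask, sets both centres. Carbonyl deletion, alkyne-to-(E)-iodoalkene conversion and a B-alkyl Suzuki coupling (C11–C12) with a farnesol-derived borane complete the target.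

Key step: step 3

Atom labels: C2 = ring CMe2, C3–C5 = ring CH2, C6 = carbinol carbon, C7 = ring CH, C8/C9 = first chain CH2CH2, C10(CH3)=C11, C12/C13 = CH2CH2, C14=C15(CH3), and so on to C24.

Assumption: the sense of induction of the copper–diphosphine catalyst cannot be carried over with confidence from unsubstituted cyclohexenone to an α-methyl, γ,γ-dimethyl enone, so the ligand antipode written in step 3 stands for whichever of the two commercial antipodes gives (S) at C7.

Step 1
Reactants: 1 isobutyraldehyde; 2 pent-1-en-3-one
Product: 4 2,4,4-trimethylcyclohex-2-en-1-one, via 2,2-dimethyl-5-oxoheptanal 3 (not isolated)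
Conditions: H2SO4 (cat.), toluene, 45 °C, then reflux (Dean–Stark)
Reagents that add atoms: none
Why: Acid-catalysed Robinson-type annulation: the enol of 1 adds to 2 in a Michael reaction, and in keto aldehyde 3 only the ethyl CH2 can reach the non-enolisable aldehyde through a six-membered aldol condensation, so the 2-methyl enone 4 is the only cyclohexenone that can form.

Step 2
Reactants: 5 (4-bromobut-1-yn-1-yl)trimethylsilane
Product: 6 4-(trimethylsilyl)but-3-yn-1-ylmagnesium bromide (titrated Et2O solution)
Conditions: Mg turnings (activated with a crystal of I2), Et2O, 35 °C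
Reagents that add atoms: magnesium, [Mg]
Why: Grignard formation by magnesium insertion into a primary C–Br bond, with the silyl cap masking the acidic alkyne position and Et2O chosen because strongly donating THF would favour uncatalysed 1,2-addition in step 3.

Step 3
Reactants: 4 2,4,4-trimethylcyclohex-2-en-1-one; 6 4-(trimethylsilyl)but-3-yn-1-ylmagnesium bromide
Product: 8 (2R,3S)-2-hydroxy-2,4,4-trimethyl-3-[4-(trimethylsilyl)but-3-yn-1-yl]cyclohexan-1-one, via bromomagnesium enolate 7 (not isolated)
Conditions: CuBr·SMe2 (5 mol %), (R)-1-[(SP)-2-(diphenylphosphino)ferrocenyl]ethyldicyclohexylphosphine (C36H44FeP2, 6 mol %), t-BuOMe, −75 °C, 6 (1.2 equiv) by syringe pump, then −40 °C; 2-(phenylsulfonyl)-3-phenyloxaziridine (1.6 equiv) in THF, −75 → −20 °C; aq NH4Cl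
Reagents that add atoms: 2-(phenylsulfonyl)-3-phenyloxaziridine, O=S(=O)(c1ccccc1)N1OC1c1ccccc1
Why: Proposed new method: the monovalent copper–diphosphine complex is alkylated by 6, binds the C6=C7 π bond of 4, adds oxidatively at C7 to a trivalent copper σ-alkyl and reductively eliminates, which makes C7–C8 and leaves enolate 7 with its double bond locked between C5 and C6, whereupon C6 attacks the oxaziridine oxygen in an SN2-type displacement that expels the sulfonimine and makes C6–O. The closest known reaction types are the CuBr·SMe2/ferrocenyl diphosphine conjugate addition of Grignard reagents to unsubstituted cyclic enones and the Davis hydroxylation of enolates released by conjugate addition, and what is new is their union in one enantioselective operation on an enone that is α-methylated and has a quaternary γ-carbon. No ring is closed. C7 (S) is set by the catalyst, which selects the enone face, and since 4 is achiral and its ring flip can always place the pseudoaxial C2 methyl anti to the attacked face, nothing in the substrate opposes that choice. C6 (R in 8) is set by the substrate: allylic strain with the C6 methyl and the gauche contacts with both C2 methyls push the C7 chain pseudoaxial, so attack at C6 beside the chain is blocked at contact distance and would run through a twist-boat, whereas attack on the other face is chair-like and meets only the more distant syn-axial C2 methyl, and the alternative half-chair with a pseudoequatorial chain exposes that same face, so both conformers place OH anti to C8. The step needs 1,4- over 1,2-selectivity, secured by slow addition of 6 at low temperature in weakly donating ethers so that only copper-bound alkyl is transferred, and it needs regiochemical fidelity of the enolate, secured because the magnesium enolate does not equilibrate before the excess oxidant (which also consumes residual 6) reaches it.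

Step 4
Reactants: 8 (2R,3S)-2-hydroxy-2,4,4-trimethyl-3-[4-(trimethylsilyl)but-3-yn-1-yl]cyclohexan-1-one
Product: 9 (E)-tosylhydrazone of 8
Conditions: TsNHNH2 (1.2 equiv), MeOH, rt → 45 °C
Reagents that add atoms: 4-methylbenzenesulfonohydrazide, Cc1ccc(cc1)S(=O)(=O)NN
Why: Hydrazone condensation at the only carbonyl under acid-free conditions that avoid an α-ketol shift; C6 is fully substituted and C7 is not enolisable, so both centres persist, and the NHTs group should lie anti to bulky C6 (either geometry serves).

Step 5
Reactants: 9 (E)-tosylhydrazone of 8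
Product: 11 (1S,2S)-1,3,3-trimethyl-2-[4-(trimethylsilyl)but-3-yn-1-yl]cyclohexan-1-ol, via tosylhydrazine 10 (not isolated)
Conditions: catecholborane (3 equiv), CHCl3, −10 °C → rt; NaOAc·3H2O (5 equiv), reflux
Reagents that add atoms: none
Why: Caglioti-type deoxygenation in its catecholborane form: B–H first masks the C6 hydroxyl as a borate, hydride then adds to C=N, and acetate-induced loss of sulfinate gives an alkyl diazene that expels N2 and leaves CH2 at C5, a near-neutral sequence known to tolerate α-oxygen substituents and too mild to hydroborate the silylalkyne.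

Step 6
Reactants: 11 (1S,2S)-1,3,3-trimethyl-2-[4-(trimethylsilyl)but-3-yn-1-yl]cyclohexan-1-ol
Product: 12 (1S,2S)-2-(but-3-yn-1-yl)-1,3,3-trimethylcyclohexan-1-ol
Conditions: K2CO3 (0.3 equiv), MeOH, rt
Reagents that add atoms: none
Why: Carbonate-catalysed methanolysis of the alkynyl C–Si bond (protodesilylation), which touches neither the tertiary alcohol nor the stereocentres.

Step 7
Reactants: 12 (1S,2S)-2-(but-3-yn-1-yl)-1,3,3-trimethylcyclohexan-1-ol
Product: 14 (1S,2S)-2-[(3E)-4-iodo-3-methylbut-3-en-1-yl]-1,3,3-trimethylcyclohexan-1-ol, via alkenylalane 13 (not isolated)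
Conditions: AlMe3 (4 equiv), Cp2ZrCl2 (0.3 equiv), CH2Cl2, 0 °C → rt; I2 in THF, −30 °C; aq K2CO3
Reagents that add atoms: trimethylaluminium, C[Al](C)C; iodine, [I][I]
Why: Negishi zirconium-catalysed carboalumination: the first equivalent of AlMe3 converts the alcohol into its aluminium alkoxide, Me–Al then adds syn to the terminal alkyne with methyl on internal C10, and iodinolysis with retention fixes the (E)-C10=C11 geometry.

Step 8
Reactants: 15 (2E,6E)-farnesol
Product: 16 (2E,6E)-farnesal
Conditions: activated MnO2 (15 equiv), CH2Cl2, rt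
Reagents that add atoms: none
Why: Heterogeneous MnO2 oxidation is selective for the allylic alcohol, stops at the aldehyde and does not isomerise the 2E double bond.

Step 9
Reactants: 16 (2E,6E)-farnesal
Product: 17 (3E,7E)-4,8,12-trimethyltrideca-1,3,7,11-tetraene
Conditions: Ph3PCH3Br, n-BuLi, THF, 0 °C; then 16, 0 °C → rt
Reagents that add atoms: methyltriphenylphosphonium bromide, C[P+](c1ccccc1)(c1ccccc1)c1ccccc1.[Br-]
Why: Wittig methylenation with the non-stabilised ylide adds C12 as a terminal CH2, creates no new alkene geometry and leaves the conjugated E double bond intact.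

Step 10
Reactants: 17 (3E,7E)-4,8,12-trimethyltrideca-1,3,7,11-tetraene; 14 (1S,2S)-2-[(3E)-4-iodo-3-methylbut-3-en-1-yl]-1,3,3-trimethylcyclohexan-1-ol
Product: 19 (1S,2S)-1,3,3-trimethyl-2-[(3E,7E,11E)-3,8,12,16-tetramethylheptadeca-3,7,11,15-tetraen-1-yl]cyclohexan-1-ol, via homofarnesyl-9-BBN 18 (not isolated)
Conditions: 17 (1.3 equiv), 9-BBN-H (1.3 equiv), THF, 0 °C → rt; then 14, PdCl2(dppf) (5 mol %), Cs2CO3 (2 equiv), DMF/THF/H2O, rt → 45 °C
Reagents that add atoms: none
Why: 9-BBN hydroborates only the monosubstituted C12=C13 end of the diene in the anti-Markovnikov sense (trisubstituted alkenes react far more slowly), and the B-alkyl Suzuki–Miyaura coupling then joins C12 to C11 with retention of the iodoalkene geometry through oxidative addition to zerovalent palladium, base-assisted transmetalation and reductive elimination, the free tertiary alcohol being a spectator.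

Compound list
1 | isobutyraldehyde | CC(C)C=O | starting material
2 | pent-1-en-3-one | CCC(=O)C=C | starting material
3 | 2,2-dimethyl-5-oxoheptanal | CCC(=O)CCC(C)(C)C=O | intermediate
4 | 2,4,4-trimethylcyclohex-2-en-1-one | CC1=CC(C)(C)CCC1=O | intermediate
5 | (4-bromobut-1-yn-1-yl)trimethylsilane | C[Si](C)(C)C#CCCBr | starting material
6 | 4-(trimethylsilyl)but-3-yn-1-ylmagnesium bromide | C[Si](C)(C)C#CCC[Mg]Br | intermediate
7 | bromomagnesium (3S)-2,4,4-trimethyl-3-[4-(trimethylsilyl)but-3-yn-1-yl]cyclohex-1-en-1-olate | C[Si](C)(C)C#CCC[C@H]1C(C)(C)CCC(O[Mg]Br)=C1C | intermediate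
8 | (2R,3S)-2-hydroxy-2,4,4-trimethyl-3-[4-(trimethylsilyl)but-3-yn-1-yl]cyclohexan-1-one (OH trans to chain) | C[Si](C)(C)C#CCC[C@H]1C(C)(C)CCC(=O)[C@]1(C)O | intermediate
9 | N'-{(1E,2R,3S)-2-hydroxy-2,4,4-trimethyl-3-[4-(trimethylsilyl)but-3-yn-1-yl]cyclohexylidene}-4-methylbenzenesulfonohydrazide | C[Si](C)(C)C#CCC[C@H]1C(C)(C)CC/C(=N\NS(=O)(=O)c2ccc(C)cc2)[C@]1(C)O | intermediate
10 | N'-{(2R,3S)-2-hydroxy-2,4,4-trimethyl-3-[4-(trimethylsilyl)but-3-yn-1-yl]cyclohexyl}-4-methylbenzenesulfonohydrazide (drawn free of boron; the transient C1 centre is undefined and is lost) | C[Si](C)(C)C#CCC[C@H]1C(C)(C)CCC(NNS(=O)(=O)c2ccc(C)cc2)[C@]1(C)O | intermediate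
11 | (1S,2S)-1,3,3-trimethyl-2-[4-(trimethylsilyl)but-3-yn-1-yl]cyclohexan-1-ol | C[Si](C)(C)C#CCC[C@H]1C(C)(C)CCC[C@]1(C)O | intermediate
12 | (1S,2S)-2-(but-3-yn-1-yl)-1,3,3-trimethylcyclohexan-1-ol | C#CCC[C@H]1C(C)(C)CCC[C@]1(C)O | intermediate
13 | {(1E)-4-[(1S,2S)-2-(dimethylalumanyloxy)-2,6,6-trimethylcyclohexyl]-2-methylbut-1-en-1-yl}dimethylalumane | C[Al](C)/C=C(\C)CC[C@H]1C(C)(C)CCC[C@]1(C)O[Al](C)C | intermediate
14 | (1S,2S)-2-[(3E)-4-iodo-3-methylbut-3-en-1-yl]-1,3,3-trimethylcyclohexan-1-ol | I/C=C(\C)CC[C@H]1C(C)(C)CCC[C@]1(C)O | intermediate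
15 | (2E,6E)-farnesol | CC(C)=CCC/C(C)=C/CC/C(C)=C/CO | starting material
16 | (2E,6E)-farnesal | CC(C)=CCC/C(C)=C/CC/C(C)=C/C=O | intermediate
17 | (3E,7E)-4,8,12-trimethyltrideca-1,3,7,11-tetraene | CC(C)=CCC/C(C)=C/CC/C(C)=C/C=C | intermediate
18 | 9-[(3E,7E)-4,8,12-trimethyltrideca-3,7,11-trien-1-yl]-9-borabicyclo[3.3.1]nonane | CC(C)=CCC/C(C)=C/CC/C(C)=C/CCB1C2CCCC1CCC2 | intermediate
19 | (1S,2S)-1,3,3-trimethyl-2-[(3E,7E,11E)-3,8,12,16-tetramethylheptadeca-3,7,11,15-tetraen-1-yl]cyclohexan-1-ol (CNP0273209.1) | CC(C)=CCC/C(C)=C/CC/C(C)=C/CC/C=C(\C)CC[C@H]1C(C)(C)CCC[C@]1(C)O | target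

Total step count: 10. Longest linear sequence: 7 (steps 1, 3, 4, 5, 6, 7, 10; the branch through step 2 is equally long).

Steps most likely to fail

**Step 3 (bears the new-method label).**
- What may go wrong:
  - The β-carbon C7 is neopentyl and the enone is α-methylated, so copper-mediated transfer may be outrun by direct 1,2-addition.
  - Enantioface discrimination may be weak on this substitution pattern.
  - The oxygen transfer may lose facial selectivity, because the face anti to the chain carries the syn-axial C2 methyl.
- Route of the fallback: it uses only known reaction types, sets out from 4 (and uses 6) and comes back at 11, so it replaces steps 3–5.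
- Corey–Bakshi–Shibata reduction of 4 with (S)-2-methyl-CBS-oxazaborolidine and BH3·SMe2 should give (1R)-2,4,4-trimethylcyclohex-2-en-1-ol F1.
- Steglich esterification with 2-(diphenylphosphanyl)benzoic acid gives the phosphine-bearing ester F2.
- Phosphine-directed, CuBr·SMe2-mediated syn-SN2′ substitution with 6 in Et2O delivers the chain to C7 on the face that held the C5 oxygen. That face is anti to the pseudoaxial C2 methyl. Chirality is transferred and the alkene moves to C5=C6, giving the silylbutynyl cyclohexene F3.
- NBS in aqueous acetone follows. Water opens the bromonium ion at tertiary C6 in a chair-like trans-diaxial manner, anti to the pseudoaxial chain, to give the bromohydrin F4.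
- LiEt3BH closes F4 to the epoxide F5, whose oxygen is trans to the chain, and opens it at the secondary C5. The C6–O bond is untouched and the product is 11.

**Step 5.**
- What may go wrong:
  - The diazene may collapse with expulsion of the neighbouring C6 oxygen, an eliminative reduction towards the ring alkene.
  - Hydride addition to the hindered C=N may stay incomplete.
- Route of the fallback: it sets out from 8 and comes back at 11, so it replaces steps 4 and 5.
- Hydroxyl-directed reduction with Me4NBH(OAc)3 in MeCN/AcOH delivers hydride to C5 from the face of the C6 hydroxyl and gives the trans-diol F6.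
- MsCl/Et3N sulfonylates only the secondary hydroxyl to give the monomesylate F7.
- LiEt3BH deprotonates the tertiary alcohol, and the alkoxide displaces the anti mesylate to reach the same epoxide F5 as above. Hydride then opens it at C5 to give 11.

**Step 10.**
- What may go wrong:
  - Hydroboration may spread to the trisubstituted alkenes.
  - Transmetalation may be slow, with protodeboronation of the borane, which would waste the advanced iodide.
- Route of the fallback: it moves the union to C12–C13, sets out from 12 and 15, and comes back at 19.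
- Alkyne 12 is carboaluminated as in step 7. Alane 13 is converted with n-BuLi into its ate complex and trapped with paraformaldehyde to give the (E)-allylic alcohol F8.
- Appel bromination (CBr4, PPh3) of the primary allylic hydroxyl gives the allylic bromide F9.
- Farnesol 15 is brominated in the same way to (2E,6E)-farnesyl bromide F10, and PhSO2Na in DMF converts this into farnesyl phenyl sulfone F11.
- Lithiated F11 (n-BuLi, THF, −78 °C), which is too weak a base to disturb the tertiary alcohol, is alkylated by F9 in a Biellmann-type coupling to give the C13 sulfone F12.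
- Reductive desulfonylation with LiEt3BH and PdCl2(dppp) (cat.) removes the sulfonyl group without moving the double bonds and gives 19.

Further compounds
F1 | step 3 | (1R)-2,4,4-trimethylcyclohex-2-en-1-ol | O[C@@H]1CCC(C)(C)C=C1C
F2 | step 3 | (1R)-2,4,4-trimethylcyclohex-2-en-1-yl 2-(diphenylphosphanyl)benzoate | O=C(O[C@@H]1CCC(C)(C)C=C1C)c1ccccc1P(c1ccccc1)c1ccccc1
F3 | step 3 | trimethyl{4-[(1S)-2,6,6-trimethylcyclohex-2-en-1-yl]but-1-yn-1-yl}silane | C[Si](C)(C)C#CCC[C@H]1C(C)(C)CCC=C1C
F4 | step 3 | (1R,2S,6R)-6-bromo-1,3,3-trimethyl-2-[4-(trimethylsilyl)but-3-yn-1-yl]cyclohexan-1-ol | C[Si](C)(C)C#CCC[C@H]1C(C)(C)CC[C@@H](Br)[C@]1(C)O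
F5 | step 3 | trimethyl{4-[(1R,2S,6S)-1,3,3-trimethyl-7-oxabicyclo[4.1.0]heptan-2-yl]but-1-yn-1-yl}silane | C[Si](C)(C)C#CCC[C@H]1C(C)(C)CC[C@@H]2O[C@]12C
F6 | step 5 | (1R,2R,6S)-1,5,5-trimethyl-6-[4-(trimethylsilyl)but-3-yn-1-yl]cyclohexane-1,2-diol | C[Si](C)(C)C#CCC[C@H]1C(C)(C)CC[C@@H](O)[C@]1(C)O
F7 | step 5 | (1R,2R,3S)-2-hydroxy-2,4,4-trimethyl-3-[4-(trimethylsilyl)but-3-yn-1-yl]cyclohexyl methanesulfonate | C[Si](C)(C)C#CCC[C@H]1C(C)(C)CC[C@@H](OS(C)(=O)=O)[C@]1(C)O
F8 | step 10 | (2E)-5-[(1S,2S)-2-hydroxy-2,6,6-trimethylcyclohexyl]-3-methylpent-2-en-1-ol | OC/C=C(\C)CC[C@H]1C(C)(C)CCC[C@]1(C)O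
F9 | step 10 | (1S,2S)-2-[(3E)-5-bromo-3-methylpent-3-en-1-yl]-1,3,3-trimethylcyclohexan-1-ol | BrC/C=C(\C)CC[C@H]1C(C)(C)CCC[C@]1(C)O
F10 | step 10 | (2E,6E)-farnesyl bromide | CC(C)=CCC/C(C)=C/CC/C(C)=C/CBr
F11 | step 10 | (2E,6E)-farnesyl phenyl sulfone | CC(C)=CCC/C(C)=C/CC/C(C)=C/CS(=O)(=O)c1ccccc1
F12 | step 10 | 13-(phenylsulfonyl) derivative of 19 (C13 undefined, erased on desulfonylation) | CC(C)=CCC/C(C)=C/CC/C(C)=C/C(C/C=C(\C)CC[C@H]1C(C)(C)CCC[C@]1(C)O)S(=O)(=O)c1ccccc1
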